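**Retrosynthetic overview**

1. Target 17 is 3-hexadecyl-2,5-dihydroxy-1,4-benzoquinone, ring atoms numbered C1 (C=O), C2 (OH), C3 (hexadecyl), C4 (C=O), C5 (OH), C6 (H). The feature used is that the para carbonyl carbons C1 and C4 flank the adjacent pair C2–C3, so the single six-membered ring divides into C1 (carbon monoxide), C2–C3 (an alkyne with boron on C2 as masked hydroxyl and the chain on C3) and C4–C5–C6 (a methoxy(vinyl)carbene).
2. 17 ⇐ 16 (hydrolysis of a C5 amino group) ⇐ 14 (amine conjugate addition at C5, steered by the C2 hydroxyl) ⇐ 13 (oxidative demethylation) ⇐ 12 (C–B oxidation).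
3. 12 ⇐ 5 + 10 by chromium-mediated three-component [3+2+1] benzannulation, which forms C3–C4, C1–C2 and C1–C6 and closes the only ring of the molecule.
4. 5 ⇐ vinyl bromide 1 + Cr(CO)6 2; 10 ⇐ 1-octadecyne 6 + isopropoxy pinacolborane 7.

Key step: step 3

Remark: the target has no stereocentre; it is drawn and made as the 2,5-dihydroxy-1,4-quinone tautomer.

**Step 1**
Reactants: 1 vinyl bromide; 2 hexacarbonylchromium
Product: 5 pentacarbonyl[methoxy(vinyl)carbene]chromium, via vinyllithium 3 (not isolated), via lithium acylate 4 (not isolated)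
Conditions: t-BuLi (2 equiv), Et2O, −78 °C; Cr(CO)6, −78 → 0 °C; Me3OBF4, CH2Cl2/H2O, 0 °C; kept cold and used at once
Reagents that add atoms: trimethyloxonium tetrafluoroborate, C[O+](C)C.F[B-](F)(F)F
Why: Bromine–lithium exchange gives vinyllithium, which adds to a carbonyl ligand of zerovalent chromium, and O-methylation of the resulting acylate completes the classical Fischer carbene synthesis.

**Step 2**
Reactants: 6 1-octadecyne; 7 2-isopropoxy-4,4,5,5-tetramethyl-1,3,2-dioxaborolane
Product: 10 2-(octadec-1-yn-1-yl)-4,4,5,5-tetramethyl-1,3,2-dioxaborolane, via lithium octadecynide 8 (not isolated), via lithium alkynylborate 9 (not isolated)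
Conditions: n-BuLi (1.0 equiv), THF, −78 °C; 7, −78 °C; HCl (2 M in Et2O, 1.05 equiv), −78 °C → rt; filtration under argon
Reagents that add atoms: none
Why: Deprotonation of the terminal alkyne and trapping of the acetylide by the alkoxyboronate gives a tetracoordinate borate, from which anhydrous HCl removes isopropoxide to release the alkynylboronate (borylation of a metal acetylide).

**Step 3**
Reactants: 5 pentacarbonyl[methoxy(vinyl)carbene]chromium; 10 2-(octadec-1-yn-1-yl)-4,4,5,5-tetramethyl-1,3,2-dioxaborolane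
Product: 12 3-hexadecyl-4-methoxy-2-(4,4,5,5-tetramethyl-1,3,2-dioxaborolan-2-yl)phenol, via tricarbonylchromium arene complex 11 (not isolated)
Conditions: 5 (1.0 equiv), 10 (1.5 equiv), THF (0.05 M), 50 °C, argon; then air, EtOAc, rt
Reagents that add atoms: none
Why: Loss of one CO from zerovalent chromium in 5 opens a site for alkyne 10, which inserts into the Cr=C bond to form C3–C4 and a chromium dienylcarbene, and migratory insertion of a CO ligand then forms C1–C2 and gives a chromium-bound dienylketene. The ring is closed by 6π-electrocyclisation of this ketene (C1–C6), and the cyclohexadienone tautomerises to the phenol, held first as the tricarbonylchromium complex 11 and freed by air. This is the Dötz benzannulation of an alkenyl(alkoxy)carbene complex of chromium with an alkynylboronate, a known pairing in which the boronate survives and is expected next to the new hydroxyl. No stereocentre is formed. The selectivity needed is CO insertion and six-ring closure over cyclobutenone, furan and five-membered-ring products, and an alkenyl carbene with a methoxy donor on chromium in THF at moderate temperature is the combination that favours it. The orientation of the alkyne needs no control, since the regioisomer with boron and chain exchanged would give the same quinone 14 after steps 4 and 5.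

**Step 4**
Reactants: 12 3-hexadecyl-4-methoxy-2-(4,4,5,5-tetramethyl-1,3,2-dioxaborolan-2-yl)phenol
Product: 13 3-hexadecyl-4-methoxybenzene-1,2-diol
Conditions: NaBO3·4H2O (3 equiv), THF/H2O (1:1), rt, argon; aq. NH4Cl; carried on crude
Reagents that add atoms: sodium perborate, [Na+].[O-]OB=O
Why: Perborate adds to boron and the aryl group migrates from boron to oxygen (oxidation of an arylboronate, as in the oxidative step of hydroboration–oxidation), under conditions mild enough to spare the methyl ether and the electron-rich ring.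

**Step 5**
Reactants: 13 3-hexadecyl-4-methoxybenzene-1,2-diol
Product: 14 3-hexadecyl-2-hydroxy-1,4-benzoquinone
Conditions: (NH4)2Ce(NO3)6 (2.2 equiv), MeCN/CH2Cl2/H2O, 0 °C
Reagents that add atoms: water, O
Why: Two-electron oxidation by tetravalent cerium with attack of water at C4 and loss of methanol (oxidative demethylation of a hydroquinone monomethyl ether) gives the hydroxyquinone, and the same product results whether cerium first engages the para-methoxyphenol pair or the catechol pair.

**Step 6**
Reactants: 14 3-hexadecyl-2-hydroxy-1,4-benzoquinone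
Product: 16 3-hexadecyl-2-hydroxy-5-(morpholin-4-yl)-1,4-benzoquinone, via aminohydroquinone 15 (not isolated)
Conditions: morpholine (3 equiv), EtOH/CH2Cl2, air, rt; 1 M HCl wash
Reagents that add atoms: morpholine, C1COCCN1
Why: Michael addition of the amine and aerobic reoxidation (oxidative amination of a quinone, known for 2-hydroxy-3-alkylbenzoquinones) should go to C5, because the ionised C2 hydroxyl ties C2–C3–C4=O up as a vinylogous carboxylate and leaves C1=O as the only activating carbonyl, whose β-carbon is C5.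

**Step 7**
Reactants: 16 3-hexadecyl-2-hydroxy-5-(morpholin-4-yl)-1,4-benzoquinone
Product: 17 3-hexadecyl-2,5-dihydroxy-1,4-benzoquinone
Conditions: 2 M H2SO4, 1,4-dioxane, 90 °C
Reagents that add atoms: water, O
Why: Acid hydrolysis of the vinylogous amide (addition of water at C5, loss of morpholinium) is the standard conversion of an aminoquinone into a hydroxyquinone, and the dihydroxyquinone is stable to aqueous acid.

**Compound list**

1 | vinyl bromide | C=CBr | starting material
2 | hexacarbonylchromium | O=C=[Cr](=C=O)(=C=O)(=C=O)(=C=O)=C=O | starting material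
3 | vinyllithium | [Li]C=C | intermediate
4 | lithium pentacarbonyl(1-oxidoprop-2-en-1-ylidene)chromate (lithium acylate) | [Li+].[O-]C(C=C)=[Cr](=C=O)(=C=O)(=C=O)(=C=O)=C=O | intermediate
5 | pentacarbonyl[methoxy(vinyl)carbene]chromium | COC(C=C)=[Cr](=C=O)(=C=O)(=C=O)(=C=O)=C=O | intermediate
6 | 1-octadecyne | CCCCCCCCCCCCCCCCC#C | starting material
7 | 2-isopropoxy-4,4,5,5-tetramethyl-1,3,2-dioxaborolane | CC(C)OB1OC(C)(C)C(C)(C)O1 | starting material
8 | lithium octadec-1-yn-1-ide | CCCCCCCCCCCCCCCCC#C[Li] | intermediate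
9 | lithium isopropoxy(octadec-1-yn-1-yl)(pinacolato)borate | [Li+].CCCCCCCCCCCCCCCCC#C[B-]1(OC(C)C)OC(C)(C)C(C)(C)O1 | intermediate
10 | 2-(octadec-1-yn-1-yl)-4,4,5,5-tetramethyl-1,3,2-dioxaborolane | CCCCCCCCCCCCCCCCC#CB1OC(C)(C)C(C)(C)O1 | intermediate
11 | tricarbonyl{η6-[3-hexadecyl-4-methoxy-2-(4,4,5,5-tetramethyl-1,3,2-dioxaborolan-2-yl)phenol]}chromium (arene and Cr(CO)3 written as two parts) | CCCCCCCCCCCCCCCCc1c(OC)ccc(O)c1B1OC(C)(C)C(C)(C)O1.O=C=[Cr](=C=O)=C=O | intermediate
12 | 3-hexadecyl-4-methoxy-2-(4,4,5,5-tetramethyl-1,3,2-dioxaborolan-2-yl)phenol | CCCCCCCCCCCCCCCCc1c(OC)ccc(O)c1B1OC(C)(C)C(C)(C)O1 | intermediate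
13 | 3-hexadecyl-4-methoxybenzene-1,2-diol | CCCCCCCCCCCCCCCCc1c(OC)ccc(O)c1O | intermediate
14 | 3-hexadecyl-2-hydroxy-1,4-benzoquinone | CCCCCCCCCCCCCCCCC1=C(O)C(=O)C=CC1=O | intermediate
15 | 3-hexadecyl-5-(morpholin-4-yl)benzene-1,2,4-triol | CCCCCCCCCCCCCCCCc1c(O)c(O)cc(N2CCOCC2)c1O | intermediate
16 | 3-hexadecyl-2-hydroxy-5-(morpholin-4-yl)-1,4-benzoquinone | CCCCCCCCCCCCCCCCC1=C(O)C(=O)C=C(N2CCOCC2)C1=O | intermediate
17 | 3-hexadecyl-2,5-dihydroxy-1,4-benzoquinone | CCCCCCCCCCCCCCCCC1=C(O)C(=O)C=C(O)C1=O | target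

**Step count**

Total step count: 7. Longest linear sequence: 6 steps (1 or 2, then 3, 4, 5, 6, 7).

**Steps most likely to fail**

Step 3. The unsubstituted vinylcarbene may be consumed by oligomerisation before it captures the alkyne. The alkyne-inserted carbene may also close without CO or stop at the four-membered ketone, so that six-ring formation becomes a minor pathway.

The fallback builds the same dienylketene without metal. It sets out from vinyl bromide 1 (through vinyllithium 3) and comes back at quinone 14.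
- Commercial diisopropyl squarate and hexadecylmagnesium bromide (THF, −78 °C) should give racemic 4-hexadecyl-4-hydroxy-2,3-di(propan-2-yloxy)cyclobut-2-en-1-one F1.
- A trace of concentrated HCl in CH2Cl2 removes propan-2-ol to give 3-hexadecyl-4-(propan-2-yloxy)cyclobut-3-ene-1,2-dione F2.
- Vinyllithium 3 adds to the ketone carbonyl next to the alkoxy-bearing carbon, the other carbonyl being a vinylogous ester, to give racemic 4-ethenyl-2-hexadecyl-4-hydroxy-3-(propan-2-yloxy)cyclobut-2-en-1-one F3.
- In refluxing toluene this opens (4π), closes (6π) and tautomerises to 2-hexadecyl-3-(propan-2-yloxy)benzene-1,4-diol F4 (thermal ring expansion of a 4-alkenyl-4-hydroxycyclobutenone).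
- Ag2O oxidises it to 2-hexadecyl-3-(propan-2-yloxy)cyclohexa-2,5-diene-1,4-dione F5, and aqueous NaOH in THF followed by HCl hydrolyses the vinylogous ester to 14.

Step 1. The vinyl complex may polymerise, or take up a second vinyllithium at its β-carbon, during acylate formation, methylation and isolation, so that too little carbene reaches step 3.

The fallback uses a β-silyl-blocked carbene. It sets out from hexacarbonylchromium 2 and comes back at phenol 12.
- Commercial (E)-(2-bromovinyl)trimethylsilane and t-BuLi (Et2O, −78 °C) give (E)-2-(trimethylsilyl)ethenyllithium F6.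
- With 2 this forms lithium pentacarbonyl[(E)-1-oxido-3-(trimethylsilyl)prop-2-en-1-ylidene]chromate F7, and Me3OBF4 gives pentacarbonyl{methoxy[(E)-2-(trimethylsilyl)ethenyl]carbene}chromium F8, which should be storable.
- Benzannulation with 10 under the conditions of step 3 places H and SiMe3 on C6 of the cyclohexadienone. A 1,3-shift of silicon from C6 to oxygen should then aromatise it to tricarbonyl{η6-[3-hexadecyl-4-methoxy-2-(4,4,5,5-tetramethyl-1,3,2-dioxaborolan-2-yl)phenoxy]trimethylsilane}chromium F9.
- Air frees [3-hexadecyl-4-methoxy-2-(4,4,5,5-tetramethyl-1,3,2-dioxaborolan-2-yl)phenoxy]trimethylsilane F10, and K2CO3 in MeOH cleaves the silyl ether to 12.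

Step 6. The ionised hydroxyquinone may add the amine too slowly, so that self-condensation and over-oxidation in the aerated amine solution compete, or addition may leak to C6. Acid-catalysed acetoxylation is not the remedy: in acetic anhydride the C2 hydroxyl becomes an acetoxy group, which directs no better than the C3 alkyl group.

The fallback lets the carbene-derived methoxy group direct the last oxygen. It sets out from catechol 13 and comes back at target 17.
- NaIO3 in MeOH/CH2Cl2 oxidises 13 to 3-hexadecyl-4-methoxycyclohexa-3,5-diene-1,2-dione F11, in which the methoxy group makes C2=O a vinylogous ester.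
- Methanol then adds at C5, β to C1=O, to give 3-hexadecyl-4,5-dimethoxybenzene-1,2-diol F12.
- The iodate oxidises this on to 3-hexadecyl-4,5-dimethoxycyclohexa-3,5-diene-1,2-dione F13 (oxidative methoxylation of catechols).
- Aqueous NaOH in EtOH and then HCl hydrolyse both vinylogous esters to 17.

**Further compounds**

F1 | step 3 | 4-hexadecyl-4-hydroxy-2,3-di(propan-2-yloxy)cyclobut-2-en-1-one (racemic) | CCCCCCCCCCCCCCCCC1(O)C(OC(C)C)=C(OC(C)C)C1=O
F2 | step 3 | 3-hexadecyl-4-(propan-2-yloxy)cyclobut-3-ene-1,2-dione | CCCCCCCCCCCCCCCCC1=C(OC(C)C)C(=O)C1=O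
F3 | step 3 | 4-ethenyl-2-hexadecyl-4-hydroxy-3-(propan-2-yloxy)cyclobut-2-en-1-one (racemic) | C=CC1(O)C(OC(C)C)=C(CCCCCCCCCCCCCCCC)C1=O
F4 | step 3 | 2-hexadecyl-3-(propan-2-yloxy)benzene-1,4-diol | CCCCCCCCCCCCCCCCc1c(O)ccc(O)c1OC(C)C
F5 | step 3 | 2-hexadecyl-3-(propan-2-yloxy)cyclohexa-2,5-diene-1,4-dione | CCCCCCCCCCCCCCCCC1=C(OC(C)C)C(=O)C=CC1=O
F6 | step 1 | (E)-2-(trimethylsilyl)ethenyllithium | [Li]/C=C/[Si](C)(C)C
F7 | step 1 | lithium pentacarbonyl[(E)-1-oxido-3-(trimethylsilyl)prop-2-en-1-ylidene]chromate | [Li+].[O-]C(/C=C/[Si](C)(C)C)=[Cr](=C=O)(=C=O)(=C=O)(=C=O)=C=O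
F8 | step 1 | pentacarbonyl{methoxy[(E)-2-(trimethylsilyl)ethenyl]carbene}chromium | COC(/C=C/[Si](C)(C)C)=[Cr](=C=O)(=C=O)(=C=O)(=C=O)=C=O
F9 | step 1 | tricarbonyl{η6-[3-hexadecyl-4-methoxy-2-(4,4,5,5-tetramethyl-1,3,2-dioxaborolan-2-yl)phenoxy]trimethylsilane}chromium (arene and Cr(CO)3 written as two parts) | CCCCCCCCCCCCCCCCc1c(OC)ccc(O[Si](C)(C)C)c1B1OC(C)(C)C(C)(C)O1.O=C=[Cr](=C=O)=C=O
F10 | step 1 | [3-hexadecyl-4-methoxy-2-(4,4,5,5-tetramethyl-1,3,2-dioxaborolan-2-yl)phenoxy]trimethylsilane | CCCCCCCCCCCCCCCCc1c(OC)ccc(O[Si](C)(C)C)c1B1OC(C)(C)C(C)(C)O1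
F11 | step 6 | 3-hexadecyl-4-methoxycyclohexa-3,5-diene-1,2-dione | CCCCCCCCCCCCCCCCC1=C(OC)C=CC(=O)C1=O
F12 | step 6 | 3-hexadecyl-4,5-dimethoxybenzene-1,2-diol | CCCCCCCCCCCCCCCCc1c(OC)c(OC)cc(O)c1O
F13 | step 6 | 3-hexadecyl-4,5-dimethoxycyclohexa-3,5-diene-1,2-dione | CCCCCCCCCCCCCCCCC1=C(OC)C(OC)=CC(=O)C1=O
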